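**Target:** methyl 2-[(3R,5S)-3,5-dimethyl-5-[(7E,9E,12Z)-pentadeca-7,9,12-trien-1-yl]-1,2-dioxolan-3-yl]acetate. The two ring methyls are trans, so CH2CO2Me is trans to the long chain.

**Retrosynthetic overview**
1. Triene last: Suzuki coupling of an (E)-alkenyl pinacol boronate (from a terminal alkene by cross-metathesis) with (1E,4Z)-1-iodohepta-1,4-diene, so the oxidation-prone triene never meets the peroxide-forming steps.
2. Key disconnection C3–CH2CO2Me: intermolecular Mukaiyama aldol-type addition of the methyl acetate silyl ketene acetal (fragment 2) to the peroxycarbenium ion from a 3-methoxy-1,2-dioxolane (fragment 1); this sets C3.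
3. The 1,2-dioxolane, the only ring of the target, comes from a β-hydroperoxy ketone (cyclic peroxyhemiketal, then methyl peroxyketal) and is closed before the key step.
4. C5–OO comes from invertive H2O2 opening of an enantioenriched oxetane, made from a 1,3-diol, made from a Sharpless epoxy alcohol. Ring order: epoxide, oxetane, then dioxolane.
5. The allylic alcohol comes from syn-carbocupration of ethyl but-2-ynoate with an oct-7-enyl copper reagent from 8-bromooct-1-ene.

Assumption: H2O2 opens the tertiary oxetane carbon with clean inversion, as known for 2,2-disubstituted oxetanes; the carbinol centre made in step 5 is carried as an epimer mixture and erased in step 11.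

**Route**

Step 1
Reactants: 1 8-bromooct-1-ene; 2 ethyl but-2-ynoate
Product: 5 ethyl (2E)-3-methylundeca-2,10-dienoate, via oct-7-en-1-ylmagnesium bromide 3 (not isolated), via oct-7-en-1-ylcopper 4 (not isolated)
Conditions: Mg, THF, 25–40 °C; CuBr·SMe2 (1.0 equiv), THF, −40 °C; then 2, −78 °C; sat. aq. NH4Cl at −78 °C
Reagents that add atoms: none
Why: Conjugate (Michael-type) syn-carbocupration of the ynoate followed by protonation of the alkenylcopper at −78 °C places the new chain cis to H, which is the (E)-enoate (typically >95:5).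

Step 2
Reactants: 5 ethyl (2E)-3-methylundeca-2,10-dienoate
Product: 6 (2E)-3-methylundeca-2,10-dien-1-ol
Conditions: iBu2AlH (2.5 equiv), CH2Cl2, −78 → 0 °C; aq. potassium sodium tartrate (KNaC4H4O6)
Reagents that add atoms: none
Why: 1,2-Reduction of the conjugated ester by the aluminium hydride gives the allylic alcohol without touching either alkene or the double-bond geometry.

Step 3
Reactants: 6 (2E)-3-methylundeca-2,10-dien-1-ol
Product: 7 [(2R,3R)-3-methyl-3-(oct-7-en-1-yl)oxiran-2-yl]methanol
Conditions: Ti(OiPr)4 (10 mol %), D-(−)-diethyl tartrate (12 mol %), tBuOOH (2 equiv, decane), 4 Å MS, CH2Cl2, −20 °C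
Reagents that add atoms: tert-butyl hydroperoxide, CC(C)(C)OO
Why: Sharpless asymmetric epoxidation epoxidises only the allylic alcohol double bond, and with D-(−)-tartrate a geraniol-type (E)-3,3-disubstituted allylic alcohol gives the (2R,3R)-epoxide (about 90–95% ee), fixing the quaternary carbon that becomes C5.

Step 4
Reactants: 7 [(2R,3R)-3-methyl-3-(oct-7-en-1-yl)oxiran-2-yl]methanol
Product: 8 (2S,3R)-3-methyl-3-(oct-7-en-1-yl)oxirane-2-carbaldehyde
Conditions: TEMPO (10 mol %), PhI(OAc)2 (1.1 equiv), CH2Cl2, 25 °C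
Reagents that add atoms: none
Why: Oxoammonium (TEMPO) oxidation stops at the aldehyde and tolerates the epoxide and the terminal alkene; the C2 descriptor becomes S only because CHO now outranks C3.

Step 5
Reactants: 8 (2S,3R)-3-methyl-3-(oct-7-en-1-yl)oxirane-2-carbaldehyde
Product: 9 1-[(2R,3R)-3-methyl-3-(oct-7-en-1-yl)oxiran-2-yl]ethan-1-ol (carbinol epimer mixture)
Conditions: MeMgBr (1.3 equiv), THF, −78 °C; H2O
Reagents that add atoms: methylmagnesium bromide, C[Mg]Br
Why: Grignard addition to the aldehyde is far faster than epoxide opening at −78 °C; the new carbinol centre forms as an epimer mixture, which does not matter because it is oxidised to the ketone in step 11.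

Step 6
Reactants: 9 1-[(2R,3R)-3-methyl-3-(oct-7-en-1-yl)oxiran-2-yl]ethan-1-ol
Product: 10 (4R)-4-methyldodec-11-ene-2,4-diol (C2 epimer mixture)
Conditions: NaAlH2(OCH2CH2OMe)2 (Red-Al, 2.5 equiv), THF, 0 → 25 °C
Reagents that add atoms: none
Why: Hydroxyl-directed Red-Al reduction of a 2,3-epoxy alcohol delivers hydride intramolecularly to C2 (the tertiary C3 is also shielded), giving the 1,3-diol with the tertiary C–O bond and its configuration untouched.

Step 7
Reactants: 10 (4R)-4-methyldodec-11-ene-2,4-diol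
Product: 11 (4R)-4-hydroxy-4-methyldodec-11-en-2-yl 4-methylbenzenesulfonate (C2 epimer mixture)
Conditions: TsCl (1.3 equiv), pyridine, DMAP (cat.), CH2Cl2, 0 → 25 °C
Reagents that add atoms: 4-methylbenzenesulfonyl chloride, Cc1ccc(cc1)S(=O)(=O)Cl
Why: Sulfonylation is selective for the secondary over the hindered tertiary hydroxyl, giving the monotosylate needed for ring closure.

Step 8
Reactants: 11 (4R)-4-hydroxy-4-methyldodec-11-en-2-yl 4-methylbenzenesulfonate
Product: 12 (2R)-2,4-dimethyl-2-(oct-7-en-1-yl)oxetane (C4 epimer mixture)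
Conditions: KOtBu (1.3 equiv), THF, 0 → 25 °C
Reagents that add atoms: none
Why: Intramolecular Williamson etherification (4-exo-tet): the tertiary alkoxide displaces the secondary tosylate with inversion at that carbon only, so the quaternary centre keeps its (R) configuration.

Step 9
Reactants: 12 (2R)-2,4-dimethyl-2-(oct-7-en-1-yl)oxetane
Product: 13 (4S)-4-hydroperoxy-4-methyldodec-11-en-2-ol (C2 epimer mixture)
Conditions: anhydrous H2O2 in Et2O (10 equiv), TMSOTf (0.2 equiv), Et2O, −78 → −40 °C; aq. NaHCO3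
Reagents that add atoms: hydrogen peroxide, OO
Why: Lewis-acid-activated oxetane perhydrolysis occurs at the more substituted, cation-stabilising carbon by backside attack of H2O2, so the C–OO centre forms with inversion, (R)-oxetane to (S)-hydroperoxide, which is C5 of the target.

Step 10
Reactants: 13 (4S)-4-hydroperoxy-4-methyldodec-11-en-2-ol
Product: 14 (4S)-4-[(2-methoxypropan-2-yl)peroxy]-4-methyldodec-11-en-2-ol (C2 epimer mixture)
Conditions: 2-methoxypropene (1.2 equiv), PPTS (2 mol %), CH2Cl2, 0 °C, 30 min; Et3N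
Reagents that add atoms: 2-methoxypropene, COC(C)=C
Why: Acid-catalysed peroxyketalisation is selective for the more nucleophilic hydroperoxide, and the monoperoxyketal is far more stable than any mixed ketal at the secondary alcohol, which therefore stays free for oxidation.

Step 11
Reactants: 14 (4S)-4-[(2-methoxypropan-2-yl)peroxy]-4-methyldodec-11-en-2-ol
Product: 15 (4S)-4-[(2-methoxypropan-2-yl)peroxy]-4-methyldodec-11-en-2-one
Conditions: Dess–Martin periodinane (1.5 equiv), pyridine (5 equiv), CH2Cl2, 0 → 25 °C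
Reagents that add atoms: none
Why: Buffered Dess–Martin oxidation converts the secondary alcohol to the methyl ketone without touching the peroxyketal or the alkene and removes the epimer mixture at C2.

Step 12
Reactants: 15 (4S)-4-[(2-methoxypropan-2-yl)peroxy]-4-methyldodec-11-en-2-one
Product: 18 (5S)-3-methoxy-3,5-dimethyl-5-(oct-7-en-1-yl)-1,2-dioxolane (C3 epimer mixture), via hydroperoxy ketone 16 (not isolated), via hydroxydioxolane 17 (not isolated)
Conditions: p-TsOH·H2O (10 mol %), MeOH, 25 °C
Reagents that add atoms: methanol, CO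
Why: Acid-catalysed methanolysis removes the 2-methoxypropan-2-yl group, the freed hydroperoxide adds to the ketone (5-exo-trig peroxyhemiketalisation) and the hemiketal is exchanged to the methyl peroxyketal; C5 is not involved and the C3 mixture is irrelevant because C3 becomes planar in the next step.

Step 13 (key step)
Reactants: 18 (5S)-3-methoxy-3,5-dimethyl-5-(oct-7-en-1-yl)-1,2-dioxolane; 19 tert-butyl[(1-methoxyethenyl)oxy]dimethylsilane
Product: 21 methyl 2-[(3R,5S)-3,5-dimethyl-5-(oct-7-en-1-yl)-1,2-dioxolan-3-yl]acetate, via peroxycarbenium ion 20 (not isolated)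
Conditions: TiCl4 (1.1 equiv), 19 (3 equiv), CH2Cl2, −78 °C; aq. NaHCO3; chromatographic separation of the C3 epimers
Reagents that add atoms: none
Why: Mukaiyama aldol-type addition: TiCl4 ionises the peroxyketal to the peroxycarbenium ion, which the silyl ketene acetal attacks much faster than the unactivated terminal alkene and preferentially anti to the larger C5 substituent, giving CH2CO2Me trans to the chain, (3R,5S); the selectivity is only modest, so the (3S,5S) epimer is removed by chromatography and the assignment checked by NOE between C3-CH2 and C5-CH3.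

Step 14
Reactants: 22 (2Z)-pent-2-en-1-ol
Product: 23 (2Z)-1-bromopent-2-ene
Conditions: CBr4 (1.1 equiv), PPh3 (1.15 equiv), CH2Cl2, 0 °C
Reagents that add atoms: carbon tetrabromide, BrC(Br)(Br)Br
Why: Appel bromination displaces the oxyphosphonium group directly at the primary carbon (SN2), leaving the (Z) double bond in place.

Step 15
Reactants: 23 (2Z)-1-bromopent-2-ene; 24 ethynyltrimethylsilane
Product: 25 [(4Z)-hept-4-en-1-yn-1-yl]trimethylsilane
Conditions: CuI (10 mol %), K2CO3 (1.5 equiv), Bu4NI (10 mol %), DMF, 25 °C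
Reagents that add atoms: none
Why: Copper-catalysed alkynylation of the allylic halide (Jeffery-type coupling) goes through the copper acetylide at the primary carbon (SN2) with retention of the (Z) geometry, giving the skipped enyne.

Step 16
Reactants: 25 [(4Z)-hept-4-en-1-yn-1-yl]trimethylsilane
Product: 26 (4Z)-hept-4-en-1-yne
Conditions: K2CO3 (0.2 equiv), MeOH, 0 → 25 °C; kept as a solution in CH2Cl2 (volatile)
Reagents that add atoms: none
Why: Methoxide-catalysed protodesilylation cleaves only the C(sp)–Si bond, and the short, cool reaction avoids base isomerisation of the skipped enyne.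

Step 17
Reactants: 26 (4Z)-hept-4-en-1-yne
Product: 28 (1E,4Z)-1-iodohepta-1,4-diene, via alkenylzirconocene chloride 27 (not isolated)
Conditions: Cp2Zr(H)Cl (Schwartz reagent, 1.2 equiv), CH2Cl2, 25 °C; then I2 (1.2 equiv), 0 °C
Reagents that add atoms: iodine, [I][I]
Why: Hydrozirconation adds Zr–H syn with zirconium at the terminal alkyne carbon (much faster than at the internal alkene), and iodinolysis of the C–Zr bond with retention gives the (1E)-iodide.

Step 18
Reactants: 21 methyl 2-[(3R,5S)-3,5-dimethyl-5-(oct-7-en-1-yl)-1,2-dioxolan-3-yl]acetate; 29 2-ethenyl-4,4,5,5-tetramethyl-1,3,2-dioxaborolane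
Product: 30 methyl 2-[(3R,5S)-3,5-dimethyl-5-[(7E)-8-(4,4,5,5-tetramethyl-1,3,2-dioxaborolan-2-yl)oct-7-en-1-yl]-1,2-dioxolan-3-yl]acetate
Conditions: second-generation Hoveyda–Grubbs catalyst RuCl2(H2IMes)(=CH-C6H4-2-OiPr) (5 mol %), 29 (3 equiv), CH2Cl2, 40 °C
Reagents that add atoms: none
Why: Olefin cross-metathesis of a terminal alkene with vinyl pinacol boronate is (E)-selective (typically >20:1), and the phosphine-free ruthenium carbene tolerates the fully substituted dialkyl peroxide and the ester.

Step 19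
Reactants: 30 methyl 2-[(3R,5S)-3,5-dimethyl-5-[(7E)-8-(4,4,5,5-tetramethyl-1,3,2-dioxaborolan-2-yl)oct-7-en-1-yl]-1,2-dioxolan-3-yl]acetate; 28 (1E,4Z)-1-iodohepta-1,4-diene
Product: 31 methyl 2-[(3R,5S)-3,5-dimethyl-5-[(7E,9E,12Z)-pentadeca-7,9,12-trien-1-yl]-1,2-dioxolan-3-yl]acetate
Conditions: Pd(dppf)Cl2 (5 mol %), K3PO4 (3 equiv), THF/H2O (degassed), 25 °C, dark
Reagents that add atoms: none
Why: Suzuki–Miyaura coupling joins the two sp2 carbons with retention at both partners, giving the (7E,9E)-diene next to the preformed (12Z)-alkene, while the mild base and temperature spare the ester and the tetrasubstituted dioxolane.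

**Compound list**

1 | 8-bromooct-1-ene | C=CCCCCCCBr | starting material
2 | ethyl but-2-ynoate | CC#CC(=O)OCC | starting material
3 | oct-7-en-1-ylmagnesium bromide | C=CCCCCCC[Mg]Br | intermediate
4 | oct-7-en-1-ylcopper (as its MgBr2 complex) | C=CCCCCCC[Cu] | intermediate
5 | ethyl (2E)-3-methylundeca-2,10-dienoate | CCOC(=O)/C=C(\C)CCCCCCC=C | intermediate
6 | (2E)-3-methylundeca-2,10-dien-1-ol | OC/C=C(\C)CCCCCCC=C | intermediate
7 | [(2R,3R)-3-methyl-3-(oct-7-en-1-yl)oxiran-2-yl]methanol | OC[C@H]1O[C@]1(C)CCCCCCC=C | intermediate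
8 | (2S,3R)-3-methyl-3-(oct-7-en-1-yl)oxirane-2-carbaldehyde | O=C[C@H]1O[C@]1(C)CCCCCCC=C | intermediate
9 | 1-[(2R,3R)-3-methyl-3-(oct-7-en-1-yl)oxiran-2-yl]ethan-1-ol, carbinol epimer mixture | CC(O)[C@H]1O[C@]1(C)CCCCCCC=C | intermediate
10 | (4R)-4-methyldodec-11-ene-2,4-diol, C2 epimer mixture | CC(O)C[C@](C)(O)CCCCCCC=C | intermediate
11 | (4R)-4-hydroxy-4-methyldodec-11-en-2-yl 4-methylbenzenesulfonate, C2 epimer mixture | CC(OS(=O)(=O)c1ccc(C)cc1)C[C@](C)(O)CCCCCCC=C | intermediate
12 | (2R)-2,4-dimethyl-2-(oct-7-en-1-yl)oxetane, C4 epimer mixture | CC1C[C@@](C)(CCCCCCC=C)O1 | intermediate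
13 | (4S)-4-hydroperoxy-4-methyldodec-11-en-2-ol, C2 epimer mixture | CC(O)C[C@@](C)(OO)CCCCCCC=C | intermediate
14 | (4S)-4-[(2-methoxypropan-2-yl)peroxy]-4-methyldodec-11-en-2-ol, C2 epimer mixture | CC(O)C[C@@](C)(OOC(C)(C)OC)CCCCCCC=C | intermediate
15 | (4S)-4-[(2-methoxypropan-2-yl)peroxy]-4-methyldodec-11-en-2-one | CC(=O)C[C@@](C)(OOC(C)(C)OC)CCCCCCC=C | intermediate
16 | (4S)-4-hydroperoxy-4-methyldodec-11-en-2-one | CC(=O)C[C@@](C)(OO)CCCCCCC=C | intermediate
17 | (5S)-3,5-dimethyl-5-(oct-7-en-1-yl)-1,2-dioxolan-3-ol, C3 epimer mixture | CC1(O)C[C@](C)(CCCCCCC=C)OO1 | intermediate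
18 | (5S)-3-methoxy-3,5-dimethyl-5-(oct-7-en-1-yl)-1,2-dioxolane, C3 epimer mixture | COC1(C)C[C@](C)(CCCCCCC=C)OO1 | intermediate
19 | tert-butyl[(1-methoxyethenyl)oxy]dimethylsilane | COC(=C)O[Si](C)(C)C(C)(C)C | starting material
20 | (5S)-3,5-dimethyl-5-(oct-7-en-1-yl)-1,2-dioxolan-3-ylium (peroxycarbenium ion) | C[C+]1C[C@](C)(CCCCCCC=C)OO1 | intermediate
21 | methyl 2-[(3R,5S)-3,5-dimethyl-5-(oct-7-en-1-yl)-1,2-dioxolan-3-yl]acetate | C=CCCCCCC[C@@]1(C)C[C@](C)(CC(=O)OC)OO1 | intermediate
22 | (2Z)-pent-2-en-1-ol | CC/C=C\CO | starting material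
23 | (2Z)-1-bromopent-2-ene | CC/C=C\CBr | intermediate
24 | ethynyltrimethylsilane | C#C[Si](C)(C)C | starting material
25 | [(4Z)-hept-4-en-1-yn-1-yl]trimethylsilane | CC/C=C\CC#C[Si](C)(C)C | intermediate
26 | (4Z)-hept-4-en-1-yne | CC/C=C\CC#C | intermediate
27 | chlorobis(cyclopentadienyl)[(1E,4Z)-hepta-1,4-dien-1-yl]zirconium | CC/C=C\C/C=C/[Zr](Cl)(C1C=CC=C1)C1C=CC=C1 | intermediate
28 | (1E,4Z)-1-iodohepta-1,4-diene | CC/C=C\C/C=C/I | intermediate
29 | 2-ethenyl-4,4,5,5-tetramethyl-1,3,2-dioxaborolane | C=CB1OC(C)(C)C(C)(C)O1 | starting material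
30 | methyl 2-[(3R,5S)-3,5-dimethyl-5-[(7E)-8-(4,4,5,5-tetramethyl-1,3,2-dioxaborolan-2-yl)oct-7-en-1-yl]-1,2-dioxolan-3-yl]acetate | CC1(C)OB(/C=C/CCCCCC[C@@]2(C)C[C@](C)(CC(=O)OC)OO2)OC1(C)C | intermediate
31 | methyl 2-[(3R,5S)-3,5-dimethyl-5-[(7E,9E,12Z)-pentadeca-7,9,12-trien-1-yl]-1,2-dioxolan-3-yl]acetate | CC/C=C\C/C=C/C=C/CCCCCC[C@@]1(C)C[C@](C)(CC(=O)OC)OO1 | target

**Summary**

Total step count: 19. Longest linear sequence: 15 steps (steps 1–13, 18 and 19, from 8-bromooct-1-ene).

Steps most likely to fail: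

Step 8 (oxetane closure at a secondary carbon). The tertiary alkoxide can fragment in a Grob sense to a methyl ketone and propene, or the tosylate can eliminate. The fallback closes the oxetane on a primary carbon and brings in the methyl group later; it sets out from 7 and comes back at 14. Red-Al reduction of 7 gives (3R)-3-methylundec-10-ene-1,3-diol F1. Selective primary tosylation gives (3R)-3-hydroxy-3-methylundec-10-en-1-yl 4-methylbenzenesulfonate F2, and KOtBu closes it to (2R)-2-methyl-2-(oct-7-en-1-yl)oxetane F3, the best-precedented substrate class for perhydrolysis. H2O2/TMSOTf opens it with inversion to (3S)-3-hydroperoxy-3-methylundec-10-en-1-ol F4. 2-Methoxypropene/PPTS gives (3S)-3-[(2-methoxypropan-2-yl)peroxy]-3-methylundec-10-en-1-ol F5, and Dess–Martin oxidation with pyridine gives (3S)-3-[(2-methoxypropan-2-yl)peroxy]-3-methylundec-10-enal F6. MeTi(OiPr)3 (THF, −78 → −20 °C), a non-basic, aldehyde-selective methyl donor that should leave the O–O bond alone, then gives 14.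

Step 13 (key addition). The facial selectivity at C3 is expected to be modest, and TiCl4 could cleave the peroxide. The fallback makes the same C3–CH2 bond by a conventional aldol addition to the ketone and closes the ring afterwards; it sets out from 15 and comes back at 21. Aldol addition of the lithium enolate of methyl (trimethylsilyl)acetate (LiN(iPr)2, THF, −78 °C) to 15 with in situ Peterson elimination gives methyl (5S)-5-[(2-methoxypropan-2-yl)peroxy]-3,5-dimethyltrideca-2,12-dienoate F7 as an E/Z mixture. AcOH/THF/H2O frees the hydroperoxide, methyl (5S)-5-hydroperoxy-3,5-dimethyltrideca-2,12-dienoate F8. Et2NH in CF3CH2OH closes the dioxolane by 5-exo peroxide conjugate addition to give 21 and its C3 epimer; because this closure is reversible, the unwanted epimer can be resubjected.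

Step 19 (Suzuki coupling beside a dioxolane). Palladium could insert into the O–O bond, or the base could open the β-peroxy ester. The fallback is metal-free olefination; it sets out from 21 and 26 and comes back at 31. Ozonolysis of 21 (O3, pyridine, CH2Cl2, −78 °C; dialkyl peroxides survive) gives methyl 2-[(3R,5S)-3,5-dimethyl-5-(7-oxoheptyl)-1,2-dioxolan-3-yl]acetate F9. Separately, 26 is treated with n-BuLi and paraformaldehyde to give (5Z)-oct-5-en-2-yn-1-ol F10, LiAlH4 trans-reduction gives (2E,5Z)-octa-2,5-dien-1-ol F11, CBr4/PPh3 gives (2E,5Z)-1-bromoocta-2,5-diene F12, and Arbuzov reaction with P(OEt)3 gives diethyl [(2E,5Z)-octa-2,5-dien-1-yl]phosphonate F13. Horner–Wadsworth–Emmons reaction of lithiated F13 (LiN(SiMe3)2, THF, −78 °C) with F9 gives 31 with an (E)-selective new double bond.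

**Further compounds**

F1 | step 8 | (3R)-3-methylundec-10-ene-1,3-diol | OCC[C@](C)(O)CCCCCCC=C
F2 | step 8 | (3R)-3-hydroxy-3-methylundec-10-en-1-yl 4-methylbenzenesulfonate | Cc1ccc(cc1)S(=O)(=O)OCC[C@](C)(O)CCCCCCC=C
F3 | step 8 | (2R)-2-methyl-2-(oct-7-en-1-yl)oxetane | C1C[C@@](C)(CCCCCCC=C)O1
F4 | step 8 | (3S)-3-hydroperoxy-3-methylundec-10-en-1-ol | OCC[C@@](C)(OO)CCCCCCC=C
F5 | step 8 | (3S)-3-[(2-methoxypropan-2-yl)peroxy]-3-methylundec-10-en-1-ol | OCC[C@@](C)(OOC(C)(C)OC)CCCCCCC=C
F6 | step 8 | (3S)-3-[(2-methoxypropan-2-yl)peroxy]-3-methylundec-10-enal | O=CC[C@@](C)(OOC(C)(C)OC)CCCCCCC=C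
F7 | step 13 | methyl (5S)-5-[(2-methoxypropan-2-yl)peroxy]-3,5-dimethyltrideca-2,12-dienoate (E/Z mixture) | COC(=O)C=C(C)C[C@@](C)(OOC(C)(C)OC)CCCCCCC=C
F8 | step 13 | methyl (5S)-5-hydroperoxy-3,5-dimethyltrideca-2,12-dienoate (E/Z mixture) | COC(=O)C=C(C)C[C@@](C)(OO)CCCCCCC=C
F9 | step 19 | methyl 2-[(3R,5S)-3,5-dimethyl-5-(7-oxoheptyl)-1,2-dioxolan-3-yl]acetate | O=CCCCCCC[C@@]1(C)C[C@](C)(CC(=O)OC)OO1
F10 | step 19 | (5Z)-oct-5-en-2-yn-1-ol | CC/C=C\CC#CCO
F11 | step 19 | (2E,5Z)-octa-2,5-dien-1-ol | CC/C=C\C/C=C/CO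
F12 | step 19 | (2E,5Z)-1-bromoocta-2,5-diene | CC/C=C\C/C=C/CBr
F13 | step 19 | diethyl [(2E,5Z)-octa-2,5-dien-1-yl]phosphonate | CCOP(=O)(OCC)C/C=C/C/C=C\CC
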